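**Retrosynthetic overview**
- Target ⇐ bis-TIPS ether of the β-hydroxy-1,3-diketone (fluoride) ⇐ the same compound with the C3 carbonyl masked as a 1,3-dithiane (hydrolysis).
- Key disconnection C2–C3: a lithiated β-keto-1,3-dithiane, i.e. a masked acyl anion carrying the whole C3–C7 arm as an enolate/dithianyl dianion, opens the CH2 terminus of an (R)-aryl oxirane.
- The (S)-carbinol comes unchanged from the epoxide, which is made from 2-chloro-4'-hydroxyacetophenone by silylation, CBS reduction and ring closure.
- The keto-dithiane comes from but-3-yn-2-one and propane-1,3-dithiol, then aldol condensation with TIPS-vanillin.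
- Rings: the target is acyclic; the only temporary rings are the oxirane (made in step 2, opened in step 6) and the 1,3-dithiane (made in step 3, opened in step 7).

Assumption: the enol C=C geometry written in the target SMILES is one tautomeric depiction of an (S)-β-hydroxy-1,3-diketone whose keto and enol forms interconvert freely, so the elements to build are the (S)-carbinol and the (E)-styryl double bond.

**Route**

Step 1
Reactants: 1 2-chloro-1-(4-hydroxyphenyl)ethan-1-one
Product: 2 2-chloro-1-[4-(triisopropylsilyloxy)phenyl]ethan-1-one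
Conditions: TIPSOTf (1.1 equiv), 2,6-lutidine (1.5 equiv), CH2Cl2, −78 → 0 °C
Reagents that add atoms: triisopropylsilyl trifluoromethanesulfonate, CC(C)[Si](C(C)C)(C(C)C)OS(=O)(=O)C(F)(F)F
Why: O-silylation of the phenol by a silyl triflate with a hindered, non-nucleophilic pyridine base is fast at low temperature and avoids the N-alkylation that imidazole or a trialkylamine would suffer with the α-chloro ketone.

Step 2
Reactants: 2 2-chloro-1-[4-(triisopropylsilyloxy)phenyl]ethan-1-one
Product: 4 (R)-2-[4-(triisopropylsilyloxy)phenyl]oxirane, via (R)-chlorohydrin 3 (not isolated)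
Conditions: (R)-Me-CBS oxazaborolidine (10 mol %), BH3·SMe2 (0.7 equiv), THF, 0 °C; MeOH quench; then 2 M aq NaOH, Et2O, 0 °C → rt
Reagents that add atoms: none
Why: Corey–Bakshi–Shibata reduction with the (R)-catalyst delivers hydride to the ketone face that gives the (R)-chlorohydrin (typically ≥95% ee for α-chloroacetophenones), and the intramolecular Williamson closure displaces chloride at CH2 only, so the benzylic centre is retained and the epoxide is (R).

Step 3
Reactants: 5 but-3-yn-2-one
Product: 6 1-(1,3-dithian-2-yl)propan-2-one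
Conditions: HS(CH2)3SH (1.05 equiv), NaOMe (0.3 equiv), MeOH/CH2Cl2, −10 °C → rt
Reagents that add atoms: propane-1,3-dithiol, SCCCS
Why: Double thia-Michael addition: thiolate adds to the ynone and the second thiol adds intramolecularly to the resulting β-thio enone, closing the six-membered dithiane, a known entry to β-keto 1,3-dithianes.

Step 4
Reactants: 7 vanillin (4-hydroxy-3-methoxybenzaldehyde)
Product: 8 3-methoxy-4-(triisopropylsilyloxy)benzaldehyde
Conditions: TIPSCl (1.1 equiv), imidazole (2 equiv), DMF, rt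
Reagents that add atoms: chlorotriisopropylsilane, CC(C)[Si](Cl)(C(C)C)C(C)C
Why: Standard imidazole-promoted O-silylation of a phenol, giving an aryl silyl ether robust enough for amines and organolithiums.

Step 5
Reactants: 6 1-(1,3-dithian-2-yl)propan-2-one; 8 3-methoxy-4-(triisopropylsilyloxy)benzaldehyde
Product: 9 (E)-1-(1,3-dithian-2-yl)-4-[3-methoxy-4-(triisopropylsilyloxy)phenyl]but-3-en-2-one
Conditions: pyrrolidine (0.5 equiv), AcOH (0.5 equiv), THF, 45 °C
Reagents that add atoms: none
Why: Amine/acid-mediated Claisen–Schmidt aldol condensation through the less substituted (methyl-side) enamine, with the hindered CH2 next to the dithiane staying out, gives the thermodynamically favoured (E)-enone under conditions that spare the aryl silyl ether.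

Step 6
Reactants: 9 (E)-1-(1,3-dithian-2-yl)-4-[3-methoxy-4-(triisopropylsilyloxy)phenyl]but-3-en-2-one; 4 (R)-2-[4-(triisopropylsilyloxy)phenyl]oxirane
Product: 12 (E)-1-{2-[(2S)-2-hydroxy-2-[4-(triisopropylsilyloxy)phenyl]ethyl]-1,3-dithian-2-yl}-4-[3-methoxy-4-(triisopropylsilyloxy)phenyl]but-3-en-2-one, via lithium dienolate 10 (not isolated), via dilithium dianion 11 (not isolated)
Conditions: LiN(SiMe3)2 (1.05 equiv), THF, −78 °C; HMPA, t-BuLi (2.1 equiv), −78 °C; then 4 (1.2 equiv), −78 → −20 °C; aq NH4Cl
Reagents that add atoms: none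
Why: Proposed new method: the amide base first turns the ketone into its cross-conjugated lithium dienolate (shielding carbonyl and enone from the alkyllithium), t-BuLi (one equivalent re-deprotonates the liberated amine) then removes the dithiane C–H, now allylic to the enolate, giving an oxido-allyl dianion that should react mainly at the sulfur-stabilised carbon (the central carbon is a node and the other allyl terminus already bears O–Li), and this masked acyl anion of a 1,3-diketone opens the oxirane by SN2 attack at the unhindered CH2 so the benzylic C–O centre is carried over untouched as (S); closest known chemistry is the Corey–Seebach opening of terminal epoxides by 2-alkyl-2-lithio-1,3-dithianes, together with γ-alkylation of β-keto ester dianions, alkoxide/dithianyl dianions of 2-(2-hydroxyalkyl)-1,3-dithianes and α-alkylation of lithiated 2-alkenyl-1,3-dithianes.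

Step 7
Reactants: 12 (E)-1-{2-[(2S)-2-hydroxy-2-[4-(triisopropylsilyloxy)phenyl]ethyl]-1,3-dithian-2-yl}-4-[3-methoxy-4-(triisopropylsilyloxy)phenyl]but-3-en-2-one
Product: 13 (1S,6E)-1-hydroxy-7-[3-methoxy-4-(triisopropylsilyloxy)phenyl]-1-[4-(triisopropylsilyloxy)phenyl]hept-6-ene-3,5-dione (5-enol form)
Conditions: Hg(ClO4)2·3H2O (2.2 equiv), CaCO3 (5 equiv), THF/H2O 5:1, 0 °C, 15 min
Reagents that add atoms: water, O
Why: Dithioacetal hydrolysis: thiophilic divalent mercury binds both sulfurs, water captures the thionium ion and the freed 1,3-diketone enolises, while CaCO3 buffers the acid so the β-hydroxy ketone neither dehydrates nor undergoes retro-aldol and the carbinol stays (S).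

Step 8
Reactants: 13 (1S,6E)-1-hydroxy-7-[3-methoxy-4-(triisopropylsilyloxy)phenyl]-1-[4-(triisopropylsilyloxy)phenyl]hept-6-ene-3,5-dione (5-enol form)
Product: 14 (1S,6E)-1-hydroxy-7-(4-hydroxy-3-methoxyphenyl)-1-(4-hydroxyphenyl)hept-6-ene-3,5-dione (5-enol form; target)
Conditions: Bu4NF (2.5 equiv), AcOH (3 equiv), THF, 0 °C
Reagents that add atoms: none
Why: Fluoride-mediated desilylation of both aryl silyl ethers, buffered with acetic acid so that the β-hydroxy-1,3-diketone and the para-hydroxybenzylic alcohol meet neither free base (retro-aldol, E1cB dehydration to the curcuminoid) nor strong acid.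

**Compound list**

1 | 2-chloro-1-(4-hydroxyphenyl)ethan-1-one | O=C(CCl)c1ccc(O)cc1 | starting material
2 | 2-chloro-1-[4-(triisopropylsilyloxy)phenyl]ethan-1-one | O=C(CCl)c1ccc(O[Si](C(C)C)(C(C)C)C(C)C)cc1 | intermediate
3 | (R)-2-chloro-1-[4-(triisopropylsilyloxy)phenyl]ethan-1-ol | ClC[C@H](O)c1ccc(O[Si](C(C)C)(C(C)C)C(C)C)cc1 | intermediate
4 | (R)-2-[4-(triisopropylsilyloxy)phenyl]oxirane | C1[C@H](O1)c1ccc(O[Si](C(C)C)(C(C)C)C(C)C)cc1 | intermediate
5 | but-3-yn-2-one | CC(=O)C#C | starting material
6 | 1-(1,3-dithian-2-yl)propan-2-one | CC(=O)CC1SCCCS1 | intermediate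
7 | vanillin (4-hydroxy-3-methoxybenzaldehyde) | COc1cc(C=O)ccc1O | starting material
8 | 3-methoxy-4-(triisopropylsilyloxy)benzaldehyde | COc1cc(C=O)ccc1O[Si](C(C)C)(C(C)C)C(C)C | intermediate
9 | (E)-1-(1,3-dithian-2-yl)-4-[3-methoxy-4-(triisopropylsilyloxy)phenyl]but-3-en-2-one | COc1cc(/C=C/C(=O)CC2SCCCS2)ccc1O[Si](C(C)C)(C(C)C)C(C)C | intermediate
10 | lithium dienolate of 9 (enolate C=C geometry not defined) | [Li+].COc1cc(/C=C/C([O-])=CC2SCCCS2)ccc1O[Si](C(C)C)(C(C)C)C(C)C | intermediate
11 | dilithium dianion of 9, lithium enolate plus 2-lithio-1,3-dithiane (enolate C=C geometry not defined) | [Li+].[Li+].COc1cc(/C=C/C([O-])=C[C-]2SCCCS2)ccc1O[Si](C(C)C)(C(C)C)C(C)C | intermediate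
12 | (E)-1-{2-[(2S)-2-hydroxy-2-[4-(triisopropylsilyloxy)phenyl]ethyl]-1,3-dithian-2-yl}-4-[3-methoxy-4-(triisopropylsilyloxy)phenyl]but-3-en-2-one | COc1cc(/C=C/C(=O)CC2(C[C@H](O)c3ccc(O[Si](C(C)C)(C(C)C)C(C)C)cc3)SCCCS2)ccc1O[Si](C(C)C)(C(C)C)C(C)C | intermediate
13 | (1S,6E)-1-hydroxy-7-[3-methoxy-4-(triisopropylsilyloxy)phenyl]-1-[4-(triisopropylsilyloxy)phenyl]hept-6-ene-3,5-dione, 5-enol form | COc1cc(/C=C/C(O)=C\C(=O)C[C@H](O)c2ccc(O[Si](C(C)C)(C(C)C)C(C)C)cc2)ccc1O[Si](C(C)C)(C(C)C)C(C)C | intermediate
14 | (1S,6E)-1-hydroxy-7-(4-hydroxy-3-methoxyphenyl)-1-(4-hydroxyphenyl)hept-6-ene-3,5-dione, 5-enol form (CNP0206527.1) | COc1cc(/C=C/C(O)=C\C(=O)C[C@H](O)c2ccc(O)cc2)ccc1O | target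

**Step count**

Total steps: 8. Longest linear sequence: 5 (steps 1, 2, 6, 7, 8; the branches through steps 3 or 4 and then 5, 6, 7, 8 are equally long).

**Steps most likely to fail, with fallbacks**

Step 6 (most at risk). The mono-enolate may open the dithiane by retro-thia-Michael before the second deprotonation, the extended anion may react at its benzylic terminus, or the epoxide may be attacked at the benzylic carbon. Fallback, setting out from 6 and returning at 12: ketalise the ketone (ethylene glycol, TsOH cat., benzene, reflux with water removal) to 2-[(2-methyl-1,3-dioxolan-2-yl)methyl]-1,3-dithiane F1. This ordinary 2-alkyl-1,3-dithiane is lithiated with n-BuLi (THF, −30 °C) and opens 4 at CH2 to give (S)-2-{2-[(2-methyl-1,3-dioxolan-2-yl)methyl]-1,3-dithian-2-yl}-1-[4-(triisopropylsilyloxy)phenyl]ethan-1-ol F2. PPTS in wet acetone (45 °C) frees the methyl ketone (S)-1-{2-[2-hydroxy-2-[4-(triisopropylsilyloxy)phenyl]ethyl]-1,3-dithian-2-yl}propan-2-one F3. Pyrrolidine/AcOH condensation of its only reactive α-position (the CH3) with 8 then gives 12; the styryl arm is thus attached after the umpolung step and no dianion is needed.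

Step 7. Hydrolysis may stall at a β-(alkylthio) enone, the diketone may bind mercury, or the product may dehydrate. Fallback, setting out from 12 and returning at 13: oxidise one sulfur with mCPBA (1.0 equiv, CH2Cl2, −78 °C) to the 1,3-dithiane 1-oxide of 12 F4 (mixture of sulfoxide diastereomers). Then trigger a metal-free Pummerer-type fragmentation with (CF3CO)2O/2,6-lutidine (MeCN, 0 °C) and work up with aqueous NaHCO3, which hydrolyses the thionium ion and any transient trifluoroacetate to give 13.

Step 5. Some condensation may occur at the CH2 next to the dithiane, or the amine may open the dithiane. Fallback, setting out from 8 and returning at 9: condense 8 with acetone (pyrrolidine/AcOH, acetone as solvent, rt) to (E)-4-[3-methoxy-4-(triisopropylsilyloxy)phenyl]but-3-en-2-one F5. Convert it with LiN(SiMe3)2/Me3SiCl (THF, −78 °C) into (E)-trimethyl{[4-(3-methoxy-4-(triisopropylsilyloxy)phenyl)buta-1,3-dien-2-yl]oxy}silane F6. Alkylate this silyl dienol ether with 1,3-dithian-2-ylium tetrafluoroborate (from 1,3-dithiane and Ph3CBF4; CH2Cl2, −78 °C); this places the dithiane on the only enolisable carbon and gives 9.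

**Further compounds**

F1 | step 6 | 2-[(2-methyl-1,3-dioxolan-2-yl)methyl]-1,3-dithiane | CC1(CC2SCCCS2)OCCO1
F2 | step 6 | (S)-2-{2-[(2-methyl-1,3-dioxolan-2-yl)methyl]-1,3-dithian-2-yl}-1-[4-(triisopropylsilyloxy)phenyl]ethan-1-ol | CC1(CC2(C[C@H](O)c3ccc(O[Si](C(C)C)(C(C)C)C(C)C)cc3)SCCCS2)OCCO1
F3 | step 6 | (S)-1-{2-[2-hydroxy-2-[4-(triisopropylsilyloxy)phenyl]ethyl]-1,3-dithian-2-yl}propan-2-one | CC(=O)CC1(C[C@H](O)c2ccc(O[Si](C(C)C)(C(C)C)C(C)C)cc2)SCCCS1
F4 | step 7 | 1,3-dithiane 1-oxide of 12 (sulfoxide diastereomers not defined) | COc1cc(/C=C/C(=O)CC2(C[C@H](O)c3ccc(O[Si](C(C)C)(C(C)C)C(C)C)cc3)SCCCS2=O)ccc1O[Si](C(C)C)(C(C)C)C(C)C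
F5 | step 5 | (E)-4-[3-methoxy-4-(triisopropylsilyloxy)phenyl]but-3-en-2-one | COc1cc(/C=C/C(C)=O)ccc1O[Si](C(C)C)(C(C)C)C(C)C
F6 | step 5 | (E)-trimethyl{[4-(3-methoxy-4-(triisopropylsilyloxy)phenyl)buta-1,3-dien-2-yl]oxy}silane | COc1cc(/C=C/C(=C)O[Si](C)(C)C)ccc1O[Si](C(C)C)(C(C)C)C(C)C
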